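Atom numbering runs along the carbon chain from the alkene terminus: C1=C2, C10 carbinol, C11–C14 ring carbons with the ring oxygen between C11 and C14, and C15–C19 the pentyl group. Compound numbers 1–21 are those fixed in the steps and in the compound list.

## Analysis of the target

Compound 21 is a 2,3,5-trisubstituted oxolane (ring atoms O, C11, C12, C13, C14) set between unbranched lipid chains. C11 carries the C10 carbinol, whose chain runs through seven methylenes to the terminal alkene C1=C2. C13 carries a dodecanoate and C14 an n-pentyl group (C15–C19). The four stereocentres are 10R, 11R, 13S and 14S: on the ring the C13 acyloxy group and the C14 pentyl group are cis, the C11 side chain is trans to both, and C10/C11 are threo. The sensitive groups are the monosubstituted alkene, the ester, and the two secondary oxygens at C10 and C13, of which exactly one is acylated. The alkene rules out hydrogenation, hydrogenolysis and electrophilic oxidants once it is present, and a carbonyl at C10 makes C11 epimerisable. The difficulty is the relay of configuration around a flexible five-membered ring that has no directing group other than oxygen, then out of the ring to C10, and the differentiation of the two carbinols without a long protecting-group sequence. The strategy rests on C14, which is bonded at once to the ring oxygen, to the oxygenated C13 and to C15. With C13 as a ketone and C15–C17 as an allyl group, this O–C(allyl)–C(=O) array is what results when an allyl group shifts from an oxonium oxygen to a neighbouring acyl-stabilised ylide carbon. One operation on an acyclic diazoketone can therefore close the ring (O–C14), form C14–C15 and set C14, with C11 from the chiral pool as the only control element; C13 and C10 are then relayed from C14 and C11.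

## Retrosynthetic reasoning

**C9–C10.** The last bond made is C9–C10, which divides 21 into aldehyde 18 and the C1–C9 Grignard reagent 20, itself from bromide 19. The cut removes the only stereocentre outside the ring together with the terminal alkene, so no earlier step has to tolerate C1=C2. The ring oxygen on C11 sits alpha to the C10 carbonyl and can form a chelate. Because the laurate is already in place in 18, the hydroxyl set free at C10 is the free hydroxyl of 21 and the two secondary oxygens never compete. The forward reaction must add to the aldehyde faster than to the ester, and from the chelate face that gives 10R.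

**C10 oxidation level.** Aldehyde 18 goes back through primary alcohol 17 to silyl ether 16. These are adjustments of protection and oxidation state at C10 only. Keeping C10 as a robust silyl ether up to this point lets acylation, metathesis and hydrogenation run without interference.

**C16=C17.** After a retro-hydrogenation to 15, the pentyl group is cut at C16=C17 into the allyl compound 13 and (Z)-hex-3-ene 14. The key step delivers three carbons at C14; the missing two arrive as half of a symmetrical alkene by cross-metathesis. Saturation at this stage has no chemoselectivity problem because no other alkene is present.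

**Ester C–O.** Laurate 13 is cut at the acyl–oxygen bond into alcohol 11 and dodecanoic acid 12. Acylation at this point meets a single free hydroxyl.

**C13–H.** Alcohol 11 comes from ketone 10 by hydride addition. The C14 allyl group next to the carbonyl should direct the hydride to the opposite face and give the cis C13 oxygen.

**O–C14 and C14–C15 (key disconnection).** Both bonds to C14 in 10 are cut together. This returns the allyl group to the ether oxygen and leaves C14 as the diazo carbon of the acyclic diazoketone 7. No other disconnection of 10 builds the ring, a carbon–carbon bond and a stereocentre in one step from a precursor with a single stereocentre. The forward reaction passes through carbenoid 8 and oxonium ylide 9 and must transfer the allyl group trans to the C11 substituent.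

**C13–C14.** Diazoketone 7 is cut between the carbonyl carbon and the diazo carbon, giving acid 5, activated as mixed anhydride 6, and a one-carbon diazo donor. This is the standard homologation of an acid to a diazomethyl ketone.

**O–allyl and the chiral pool.** Acid 5 comes from ester 4, whose allyl ether is cut at the O–CH2 bond to give the β-hydroxy ester 3. Ester 3 is the primary silyl ether of diol 2, and 2 is the product of chemoselective reduction of the α-hydroxy ester group of dimethyl (R)-malate 1. The carbinol carbon of 1 becomes C11 without any bond to it being broken. Its two ester groups are differentiated by the neighbouring hydroxyl, which makes one of them C10 and the other C13.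

## Alternatives that were turned down

**Alternative 1:** dichloroketene cycloaddition and oxidative ring expansion.
- **Disconnection.** The ring oxygen is taken out of the O–C14 linkage (retro-Baeyer–Villiger), giving a cyclobutanone with a temporary C11–C14 bond. This is then cut across C12–C13 and C11–C14 into a ketene and an enol ether.
- **Forward key step.** Dichloroketene A2 adds in a [2+2] sense to the Z-enol ether A1, whose 1-arylethyl group blocks one face, to give cyclobutanone A3 with the C13 oxygen and the C14 pentyl group cis. Dechlorination and peracid ring expansion, with migration of the more substituted C14, would give lactone A4.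
- **For.** The cis C13/C14 pair follows directly from the enol ether geometry and the auxiliary in one step, independent of any ketone reduction.
- **Against.** In A4 the carbon C11 is a lactone carbonyl. The C10–C11 bond and both the C10 and C11 stereocentres would still have to be made, by nucleophilic substitution on a lactol-derived oxocarbenium ion. The facial preference of that ion is set mainly by the C13 alkoxy group, not by the requirement to be trans to pentyl, and the exocyclic carbinol would need a further selective step. The auxiliary is stoichiometric and must be cleaved and replaced by the laurate.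
- **Comparison.** A3 secures the C13/C14 relationship more directly than the reduction of 10 in step 7 does. The chosen route instead buys C11 with the correct configuration and oxidation level, makes C10 accessible by chelation control, and needs no auxiliary.

**Alternative 2:** epoxidation of a dihydrofuran and syn alkyl transfer.
- **Disconnection.** The C13–O and C14–C15 bonds are cut across a C13=C14 enol ether, leading to the 2,3-dihydrofuran A5, which already carries the complete benzyl-protected C1–C10 side chain.
- **Forward key step.** Dimethyldioxirane A6 epoxidises A5 on the face away from the C11 substituent to give epoxide A7. Al(C5H11)3 A8 opens A7 at C14 with delivery of pentyl on the side of the departing oxygen, giving alcohol A9.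
- **For.** C13 and C14 are set in one flask, and the pentyl group arrives intact. No chain extension and no ketone reduction are needed, and C10 is already in place.
- **Against.** A5 must first be made as a single stereoisomer with C10 and C11 defined, which takes several steps. The C11 substituent that is to steer the epoxidation is 1,3 to the alkene across the ring oxygen on a nearly flat ring, so its bias is modest. A6 must leave C1=C2 untouched, and A7 is a labile acetal-type epoxide. A8 is not an off-the-shelf reagent and gives up only one of its three alkyl groups. Syn opening depends on internal delivery and can leak to anti opening. The benzyl group must later be removed without hydrogenolysis because of C1=C2.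
- **Comparison.** This alternative is stronger in step economy at the stage where stereochemistry is set. The chosen route offers three substrate-controlled steps on well-understood templates, commercial reagents, and a terminal alkene that enters only in the last step.

**Alternative 3:** allylsilane–aldehyde [3+2] annulation.
- **Disconnection.** The ring is cut at C11–C12 and O–C14 into the α-benzyloxy aldehyde A10, whose carbonyl carbon is C11, and the α-branched allylsilane A11, which supplies C12–C14 and the pentyl group.
- **Forward key step.** SnCl4 A12 chelates A10 and the alkene terminus of A11 adds to the carbonyl. Silicon then shifts from C14 to C13 and the alkoxide closes the ring at C14, giving silyl oxolane A13. The silicon is later oxidised to the C13 hydroxyl.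
- **For.** This is the most convergent plan. All carbons and the C10, C11 and C14 stereocentres are assembled in one step, and chelation sets the C10/C11 relationship at the same time.
- **Against.** In A13 silicon is trans to the pentyl group, so oxidation with retention gives the C13-epimeric alcohol A14, and an inversion on a hindered ring carbinol is needed. Converting the dimethylphenylsilyl group to hydroxyl requires electrophilic removal of the phenyl group followed by peroxide, which C1=C2 would not survive. The alkene would have to be masked or introduced later, which gives up the convergence. A10 and A11 each need a multistep enantioselective preparation. Simple allyl transfer without ring closure is a known leak.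
- **Comparison.** This alternative is stronger in convergence and in setting C10 with the ring. The chosen route keeps oxygen on C13 from the outset as a carbonyl, obtains the cis C13 configuration directly, and never exposes the terminal alkene to oxidants.

Key step: step 6

Remark on the chemistry: diazomethane is taken as a freshly distilled ethereal solution prepared from commercial N-methyl-N-nitroso-p-toluenesulfonamide and KOH. Compound 15 is expected as an E/Z mixture, which does not matter because the double bond is hydrogenated in step 10.

## Route

Step 1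
Reactants: 1 dimethyl (R)-malate
Product: 2 methyl (3R)-3,4-dihydroxybutanoate
Conditions: BH3·SMe2 (1.0 equiv), NaBH4 (5 mol %), THF, 0 °C → rt; MeOH quench, co-evaporation with MeOH
Reagents that add atoms: none
Why: Hydroxyl-directed borane reduction: the alkoxyborane formed at the free hydroxyl delivers hydride through a five-membered chelate to the adjacent ester only, so the β-ester survives; the carbinol carbon (future C11) is not involved and stays R.

Step 2
Reactants: 2 methyl (3R)-3,4-dihydroxybutanoate
Product: 3 methyl (3R)-4-(tert-butyldiphenylsilyloxy)-3-hydroxybutanoate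
Conditions: t-BuPh2SiCl (1.05 equiv), imidazole, CH2Cl2, 0 °C
Reagents that add atoms: tert-butyl(chloro)diphenylsilane, CC(C)(C)[Si](Cl)(c1ccccc1)c1ccccc1
Why: Silyl ether formation with a bulky chlorosilane is selective for the primary hydroxyl at low temperature, leaving the secondary hydroxyl free for step 3.

Step 3
Reactants: 3 methyl (3R)-4-(tert-butyldiphenylsilyloxy)-3-hydroxybutanoate
Product: 4 methyl (3R)-3-(allyloxy)-4-(tert-butyldiphenylsilyloxy)butanoate
Conditions: allyl 2,2,2-trichloroacetimidate (2 equiv), TfOH (10 mol %), cyclohexane/CH2Cl2, 0 °C → rt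
Reagents that add atoms: allyl 2,2,2-trichloroacetimidate, C=CCOC(=N)C(Cl)(Cl)Cl
Why: Acid-catalysed O-alkylation with a trichloroacetimidate avoids the alkoxide that would cause retro-aldol cleavage, β-elimination or silyl migration in this β-hydroxy ester; the C–O bond at C11 is not broken, so its configuration is retained.

Step 4
Reactants: 4 methyl (3R)-3-(allyloxy)-4-(tert-butyldiphenylsilyloxy)butanoate
Product: 5 (3R)-3-(allyloxy)-4-(tert-butyldiphenylsilyloxy)butanoic acid
Conditions: LiOH·H2O (2 equiv), THF/H2O, 0 °C → rt; then 1 M HCl to pH 3–4 at 0 °C
Reagents that add atoms: lithium hydroxide (source of the carboxyl OH oxygen), [Li+].[OH-]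
Why: Ester saponification; cold LiOH limits E1cB loss of the β-allyloxy group, and the tert-butyldiphenylsilyl ether tolerates these conditions.

Step 5
Reactants: 5 (3R)-3-(allyloxy)-4-(tert-butyldiphenylsilyloxy)butanoic acid
Product: 7 (4R)-4-(allyloxy)-5-(tert-butyldiphenylsilyloxy)-1-diazopentan-2-one, via isobutyl carbonic mixed anhydride 6 (not isolated)
Conditions: i-BuOCOCl (1.1 equiv), Et3N (1.1 equiv), Et2O, −20 → 0 °C; then CH2N2 (excess, Et2O), 0 °C → rt
Reagents that add atoms: diazomethane, C=[N+]=[N-]; isobutyl chloroformate, CC(C)COC(=O)Cl (its atoms are carried only in 6 and are lost again)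
Why: Acylation of diazomethane by a mixed carbonic anhydride (the first stage of an Arndt–Eistert sequence) forms C13–C14; the isobutyl carbonate leaving group takes up the proton, so no HCl is present to turn the diazoketone into a chloromethyl ketone.

Step 6
Reactants: 7 (4R)-4-(allyloxy)-5-(tert-butyldiphenylsilyloxy)-1-diazopentan-2-one
Product: 10 (2S,5R)-2-allyl-5-[(tert-butyldiphenylsilyloxy)methyl]dihydrofuran-3(2H)-one, via copper carbenoid 8 (not isolated), via allyloxonium ylide 9 (not isolated)
Conditions: Cu(acac)2 (10 mol %), THF, reflux, slow addition of 7 at high dilution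
Reagents that add atoms: none
Why: Cu(acac)2, a divalent copper precatalyst, decomposes the diazoketone with loss of N2 to the electrophilic copper carbenoid 8 at C14. A lone pair of the allyl ether oxygen adds to the carbenoid carbon; this closes the oxolane through the O–C14 bond in a five-membered exo-type closure (O, C11, C12, C13 and C14 in the ring, the C=Cu bond outside it) and releases copper to give the cyclic allyloxonium ylide 9. A concerted suprafacial [2,3]-sigmatropic shift through a five-membered envelope transition state then moves the allyl group from oxygen to C14 and forms C14–C15. The closest known reaction type is the copper-catalysed tandem oxonium ylide formation and [2,3]-rearrangement of allyl ethers of diazoketones, which gives 2,5-trans-dihydrofuran-3(2H)-ones. The one new stereocentre, C14, is controlled by C11: in the ylide envelope the silyloxymethyl group is pseudo-equatorial, the allyl group on oxygen lies on the ring face away from it, and the shift delivers allyl to that same face of C14, so C14 becomes S and trans to the C11 substituent while C11 itself is untouched. The step needs ylide formation to win over 1,5 C–H insertion at the C10 methylene, cyclopropanation of the allyl alkene and carbenoid dimerisation, and the [2,3]-shift to win over a [1,2]-shift. The copper carbenoid prefers the Lewis-basic ether oxygen to C–H bonds, the bulky and inductively deactivating silyl ether shields the C10–H bonds, the unhindered allyl group makes the concerted shift fast, and slow addition at high dilution suppresses dimerisation.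

Step 7
Reactants: 10 (2S,5R)-2-allyl-5-[(tert-butyldiphenylsilyloxy)methyl]dihydrofuran-3(2H)-one
Product: 11 (2S,3S,5R)-2-allyl-5-[(tert-butyldiphenylsilyloxy)methyl]tetrahydrofuran-3-ol
Conditions: LiBH(s-Bu)3 (1.2 equiv), THF, −78 °C; then aq. NaOH, H2O2, 0 °C
Reagents that add atoms: none
Why: Diastereoselective ketone reduction with a bulky trialkylborohydride, which attacks the C13 carbonyl from the ring face opposite the adjacent C14 allyl group (1,2-induction), so the new hydroxyl is cis to allyl (13S); the low temperature keeps the epimerisable C14 intact until the ketone is gone.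

Step 8
Reactants: 11 (2S,3S,5R)-2-allyl-5-[(tert-butyldiphenylsilyloxy)methyl]tetrahydrofuran-3-ol; 12 dodecanoic acid
Product: 13 (2S,3S,5R)-2-allyl-5-[(tert-butyldiphenylsilyloxy)methyl]tetrahydrofuran-3-yl dodecanoate
Conditions: DCC (1.3 equiv), DMAP (0.2 equiv), CH2Cl2, 0 °C → rt
Reagents that add atoms: none
Why: Steglich esterification acylates the only free hydroxyl with retention at C13, since the C13–O bond is not broken.

Step 9
Reactants: 13 (2S,3S,5R)-2-allyl-5-[(tert-butyldiphenylsilyloxy)methyl]tetrahydrofuran-3-yl dodecanoate; 14 (Z)-hex-3-ene
Product: 15 (2S,3S,5R)-5-[(tert-butyldiphenylsilyloxy)methyl]-2-(pent-2-en-1-yl)tetrahydrofuran-3-yl dodecanoate (E/Z mixture)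
Conditions: second-generation Grubbs catalyst (H2IMes)(PCy3)Cl2Ru=CHPh (5 mol %), 14 (10 equiv), CH2Cl2, 40 °C
Reagents that add atoms: none
Why: Olefin cross-metathesis of a reactive terminal alkene with an excess of a symmetrical internal alkene transfers a propylidene unit and turns allyl into pent-2-enyl; the symmetrical partner can give only one cross product, and the but-1-ene formed is volatile.

Step 10
Reactants: 15 (2S,3S,5R)-5-[(tert-butyldiphenylsilyloxy)methyl]-2-(pent-2-en-1-yl)tetrahydrofuran-3-yl dodecanoate
Product: 16 (2S,3S,5R)-5-[(tert-butyldiphenylsilyloxy)methyl]-2-pentyltetrahydrofuran-3-yl dodecanoate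
Conditions: H2 (1 atm), 10% Pd/C, EtOAc, rt
Reagents that add atoms: none
Why: Heterogeneous catalytic hydrogenation of the only alkene present; the silyl ether and the ester are inert, and no stereocentre is affected.

Step 11
Reactants: 16 (2S,3S,5R)-5-[(tert-butyldiphenylsilyloxy)methyl]-2-pentyltetrahydrofuran-3-yl dodecanoate
Product: 17 (2S,3S,5R)-5-(hydroxymethyl)-2-pentyltetrahydrofuran-3-yl dodecanoate
Conditions: HF·pyridine, pyridine, THF, 0 °C → rt
Reagents that add atoms: none
Why: Fluoride-mediated cleavage of the Si–O bond under buffered, non-basic conditions, so the laurate is neither hydrolysed nor transferred; the trans arrangement of the C13 ester and the C11 arm also disfavours acyl migration.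

Step 12
Reactants: 17 (2S,3S,5R)-5-(hydroxymethyl)-2-pentyltetrahydrofuran-3-yl dodecanoate
Product: 18 (2S,3S,5R)-5-formyl-2-pentyltetrahydrofuran-3-yl dodecanoate
Conditions: Dess–Martin periodinane (1.3 equiv), CH2Cl2, 0 °C → rt; aq. Na2S2O3/NaHCO3 work-up; used crude
Reagents that add atoms: none
Why: Dess–Martin oxidation takes the primary alcohol to the aldehyde under near-neutral conditions, which, with immediate use, protects the epimerisable C11.

Step 13
Reactants: 19 9-bromonon-1-ene
Product: 20 non-8-en-1-ylmagnesium bromide
Conditions: Mg turnings, I2 (cat.), Et2O, rt → reflux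
Reagents that add atoms: magnesium, [Mg]
Why: Grignard formation by insertion of magnesium into the primary C–Br bond; the remote terminal alkene is inert because no favourable ring size is available for radical cyclisation.

Step 14
Reactants: 18 (2S,3S,5R)-5-formyl-2-pentyltetrahydrofuran-3-yl dodecanoate; 20 non-8-en-1-ylmagnesium bromide
Product: 21 (2S,3S,5R)-5-[(1R)-1-hydroxydec-9-en-1-yl]-2-pentyltetrahydrofuran-3-yl dodecanoate
Conditions: MgBr2·OEt2 (3 equiv), CH2Cl2, −78 °C, 20 min; then 20 (1.3 equiv, Et2O), −78 °C; sat. aq. NH4Cl
Reagents that add atoms: none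
Why: Cram chelate-controlled Grignard addition: MgBr2 bridges the aldehyde oxygen and the ring oxygen, and the nucleophile enters from the face of the C11–H, away from C12, which gives the threo 10R carbinol; at −78 °C the aldehyde reacts far faster than the hindered secondary ester.

## Compound list

1 | dimethyl (R)-malate | COC(=O)[C@H](O)CC(=O)OC | starting material
2 | methyl (3R)-3,4-dihydroxybutanoate | OC[C@H](O)CC(=O)OC | intermediate
3 | methyl (3R)-4-(tert-butyldiphenylsilyloxy)-3-hydroxybutanoate | CC(C)(C)[Si](c1ccccc1)(c1ccccc1)OC[C@H](O)CC(=O)OC | intermediate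
4 | methyl (3R)-3-(allyloxy)-4-(tert-butyldiphenylsilyloxy)butanoate | CC(C)(C)[Si](c1ccccc1)(c1ccccc1)OC[C@H](OCC=C)CC(=O)OC | intermediate
5 | (3R)-3-(allyloxy)-4-(tert-butyldiphenylsilyloxy)butanoic acid | CC(C)(C)[Si](c1ccccc1)(c1ccccc1)OC[C@H](OCC=C)CC(=O)O | intermediate
6 | (3R)-3-(allyloxy)-4-(tert-butyldiphenylsilyloxy)butanoic isobutyl carbonic anhydride | CC(C)(C)[Si](c1ccccc1)(c1ccccc1)OC[C@H](OCC=C)CC(=O)OC(=O)OCC(C)C | intermediate (not isolated)
7 | (4R)-4-(allyloxy)-5-(tert-butyldiphenylsilyloxy)-1-diazopentan-2-one | CC(C)(C)[Si](c1ccccc1)(c1ccccc1)OC[C@H](OCC=C)CC(=O)C=[N+]=[N-] | intermediate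
8 | copper carbenoid of 7 at C14 (ancillary ligands on copper not drawn) | CC(C)(C)[Si](c1ccccc1)(c1ccccc1)OC[C@H](OCC=C)CC(=O)C=[Cu] | intermediate (not isolated)
9 | cyclic allyloxonium ylide: 1-allyl-5-[(tert-butyldiphenylsilyloxy)methyl]-3-oxooxolan-1-ium-2-ide, C11 as in 7 | CC(C)(C)[Si](c1ccccc1)(c1ccccc1)OC[C@H]1CC(=O)[CH-][O+]1CC=C | intermediate (not isolated)
10 | (2S,5R)-2-allyl-5-[(tert-butyldiphenylsilyloxy)methyl]dihydrofuran-3(2H)-one | CC(C)(C)[Si](c1ccccc1)(c1ccccc1)OC[C@H]1CC(=O)[C@H](CC=C)O1 | intermediate
11 | (2S,3S,5R)-2-allyl-5-[(tert-butyldiphenylsilyloxy)methyl]tetrahydrofuran-3-ol | CC(C)(C)[Si](c1ccccc1)(c1ccccc1)OC[C@H]1C[C@H](O)[C@H](CC=C)O1 | intermediate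
12 | dodecanoic acid | CCCCCCCCCCCC(=O)O | starting material
13 | (2S,3S,5R)-2-allyl-5-[(tert-butyldiphenylsilyloxy)methyl]tetrahydrofuran-3-yl dodecanoate | CC(C)(C)[Si](c1ccccc1)(c1ccccc1)OC[C@H]1C[C@H](OC(=O)CCCCCCCCCCC)[C@H](CC=C)O1 | intermediate
14 | (Z)-hex-3-ene | CC/C=C\CC | starting material
15 | (2S,3S,5R)-5-[(tert-butyldiphenylsilyloxy)methyl]-2-(pent-2-en-1-yl)tetrahydrofuran-3-yl dodecanoate (E/Z mixture, E isomer drawn) | CC(C)(C)[Si](c1ccccc1)(c1ccccc1)OC[C@H]1C[C@H](OC(=O)CCCCCCCCCCC)[C@H](C/C=C/CC)O1 | intermediate
16 | (2S,3S,5R)-5-[(tert-butyldiphenylsilyloxy)methyl]-2-pentyltetrahydrofuran-3-yl dodecanoate | CC(C)(C)[Si](c1ccccc1)(c1ccccc1)OC[C@H]1C[C@H](OC(=O)CCCCCCCCCCC)[C@H](CCCCC)O1 | intermediate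
17 | (2S,3S,5R)-5-(hydroxymethyl)-2-pentyltetrahydrofuran-3-yl dodecanoate | OC[C@H]1C[C@H](OC(=O)CCCCCCCCCCC)[C@H](CCCCC)O1 | intermediate
18 | (2S,3S,5R)-5-formyl-2-pentyltetrahydrofuran-3-yl dodecanoate | O=C[C@H]1C[C@H](OC(=O)CCCCCCCCCCC)[C@H](CCCCC)O1 | intermediate
19 | 9-bromonon-1-ene | C=CCCCCCCCBr | starting material
20 | non-8-en-1-ylmagnesium bromide | C=CCCCCCCC[Mg]Br | intermediate
21 | (2S,3S,5R)-5-[(1R)-1-hydroxydec-9-en-1-yl]-2-pentyltetrahydrofuran-3-yl dodecanoate | C=CCCCCCCC[C@@H](O)[C@H]1C[C@H](OC(=O)CCCCCCCCCCC)[C@H](CCCCC)O1 | target

## Step count and least certain steps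

Total step count: 14. Longest linear sequence: 13 steps (steps 1–12 and 14, from 1 to 21); step 13 is a one-step side branch.

**Step 6, the key step.**
- What may go wrong: the carbenoid may be diverted into 1,5 C–H insertion at the C10 methylene next to the silyloxy group, or into dimerisation. Facial control in the allyl transfer may be incomplete, or a [1,2]-shift may intrude, which erodes the trans relationship at C14. Ketone 10 can also epimerise at C14 on prolonged handling.
- Fallback: it sets out from 3 and comes back to the route at 16, replacing the carbenoid chemistry by a directed epoxidation and ring closure that installs the pentyl group directly.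
  - Silylation of 3 (Et3SiCl, imidazole) should give methyl (3R)-4-(tert-butyldiphenylsilyloxy)-3-(triethylsilyloxy)butanoate F1.
  - Reduction with i-Bu2AlH at −78 °C should give (3R)-4-(tert-butyldiphenylsilyloxy)-3-(triethylsilyloxy)butanal F2.
  - A Z-selective Wittig reaction with hexyltriphenylphosphonium bromide and NaN(SiMe3)2 at −78 °C should give (2R,4Z)-1-(tert-butyldiphenylsilyloxy)-2-(triethylsilyloxy)dec-4-ene F3.
  - Mild acid methanolysis of the triethylsilyl ether should give (2R,4Z)-1-(tert-butyldiphenylsilyloxy)dec-4-en-2-ol F4.
  - Hydroxyl-directed epoxidation (VO(acac)2, t-BuOOH) is expected to pass through a chair-like vanadate transition state in which allylic strain of the Z-alkene holds a C12–H in the alkene plane and the C10 arm is equatorial. Oxygen is then delivered to the face that gives the 11,13-syn epoxy alcohol (2R)-1-(tert-butyldiphenylsilyloxy)-3-[(2S,3R)-3-pentyloxiran-2-yl]propan-2-ol F5.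
  - Acid-catalysed 5-endo opening of F5 at C14 with inversion (camphorsulfonic acid, CH2Cl2, if it does not occur in the epoxidation flask) should give (2S,3S,5R)-5-[(tert-butyldiphenylsilyloxy)methyl]-2-pentyltetrahydrofuran-3-ol F6.
  - Steglich esterification of F6 with 12, as in step 8, gives 16.

**Step 14.**
- What may go wrong: chelation may be incomplete, so that the Felkin–Anh pathway competes and facial selectivity at C10 falls. The Grignard reagent may also add to the laurate carbonyl or enolise the aldehyde, which epimerises C11.
- Fallback: it sets out from 18 and 20 and comes back at 21, separating chemoselectivity from stereocontrol.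
  - Transmetalation of 20 with ClTi(OiPr)3 should give non-8-en-1-yltitanium triisopropoxide F7, which adds to aldehydes but not to esters.
  - Addition of F7 to 18 is expected to give (2S,3S,5R)-5-(1-hydroxydec-9-en-1-yl)-2-pentyltetrahydrofuran-3-yl dodecanoate as a mixture of C10 epimers F8.
  - Dess–Martin oxidation of F8 should give (2S,3S,5R)-5-(dec-9-enoyl)-2-pentyltetrahydrofuran-3-yl dodecanoate F9.
  - Reduction of F9 with LiBH(s-Bu)3 at −78 °C should follow the Felkin–Anh course, with the ring oxygen anti to the incoming hydride, and give the threo alcohol 21 without touching the ester.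

**Step 7.**
- What may go wrong: facial selectivity may be poor, because the hydride has to enter on the ring face that also carries the C11 silyloxymethyl group; that would leave part of the material as the C13 epimer.
- Fallback: it sets out from 10 and comes back at 13, making both epimers useful. Reduction with NaBH4 in MeOH at low temperature would give 11 together with (2S,3R,5R)-2-allyl-5-[(tert-butyldiphenylsilyloxy)methyl]tetrahydrofuran-3-ol F10, to be separated by chromatography. F10 is then esterified with 12 under Mitsunobu conditions (PPh3, diisopropyl azodicarboxylate, THF), which inverts C13 and gives 13 directly. Alcohol 11 is acylated as in step 8.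

**Step 9.**
- What may go wrong: ruthenium hydride species may move the allyl double bond before metathesis, which leads to chain-shortened homologues. Compound 13 may also homodimerise, or turnover may be slow.
- Fallback: it sets out from 13 and comes back at 16, building the two extra carbons by cross-coupling.
  - Hydroboration of the allyl group with 9-borabicyclo[3.3.1]nonane should give the B-alkyl borane (2S,3S,5R)-2-[3-(9-borabicyclo[3.3.1]nonan-9-yl)propyl]-5-[(tert-butyldiphenylsilyloxy)methyl]tetrahydrofuran-3-yl dodecanoate F11, which is not isolated.
  - B-alkyl Suzuki–Miyaura coupling of F11 with bromoethene (PdCl2(dppf), aq. K3PO4, THF/DMF) should give (2S,3S,5R)-5-[(tert-butyldiphenylsilyloxy)methyl]-2-(pent-4-en-1-yl)tetrahydrofuran-3-yl dodecanoate F12.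
  - Hydrogenation of F12 as in step 10 gives 16.

## Further compounds

F1 | step 6 | methyl (3R)-4-(tert-butyldiphenylsilyloxy)-3-(triethylsilyloxy)butanoate | CC(C)(C)[Si](c1ccccc1)(c1ccccc1)OC[C@H](O[Si](CC)(CC)CC)CC(=O)OC
F2 | step 6 | (3R)-4-(tert-butyldiphenylsilyloxy)-3-(triethylsilyloxy)butanal | CC(C)(C)[Si](c1ccccc1)(c1ccccc1)OC[C@H](O[Si](CC)(CC)CC)CC=O
F3 | step 6 | (2R,4Z)-1-(tert-butyldiphenylsilyloxy)-2-(triethylsilyloxy)dec-4-ene | CC(C)(C)[Si](c1ccccc1)(c1ccccc1)OC[C@H](O[Si](CC)(CC)CC)C/C=C\CCCCC
F4 | step 6 | (2R,4Z)-1-(tert-butyldiphenylsilyloxy)dec-4-en-2-ol | CC(C)(C)[Si](c1ccccc1)(c1ccccc1)OC[C@H](O)C/C=C\CCCCC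
F5 | step 6 | (2R)-1-(tert-butyldiphenylsilyloxy)-3-[(2S,3R)-3-pentyloxiran-2-yl]propan-2-ol | CC(C)(C)[Si](c1ccccc1)(c1ccccc1)OC[C@H](O)C[C@@H]1O[C@@H]1CCCCC
F6 | step 6 | (2S,3S,5R)-5-[(tert-butyldiphenylsilyloxy)methyl]-2-pentyltetrahydrofuran-3-ol | CC(C)(C)[Si](c1ccccc1)(c1ccccc1)OC[C@H]1C[C@H](O)[C@H](CCCCC)O1
F7 | step 14 | non-8-en-1-yltitanium triisopropoxide | C=CCCCCCCC[Ti](OC(C)C)(OC(C)C)OC(C)C
F8 | step 14 | (2S,3S,5R)-5-(1-hydroxydec-9-en-1-yl)-2-pentyltetrahydrofuran-3-yl dodecanoate, mixture of C10 epimers | C=CCCCCCCCC(O)[C@H]1C[C@H](OC(=O)CCCCCCCCCCC)[C@H](CCCCC)O1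
F9 | step 14 | (2S,3S,5R)-5-(dec-9-enoyl)-2-pentyltetrahydrofuran-3-yl dodecanoate | C=CCCCCCCCC(=O)[C@H]1C[C@H](OC(=O)CCCCCCCCCCC)[C@H](CCCCC)O1
F10 | step 7 | (2S,3R,5R)-2-allyl-5-[(tert-butyldiphenylsilyloxy)methyl]tetrahydrofuran-3-ol | CC(C)(C)[Si](c1ccccc1)(c1ccccc1)OC[C@H]1C[C@@H](O)[C@H](CC=C)O1
F11 | step 9 | (2S,3S,5R)-2-[3-(9-borabicyclo[3.3.1]nonan-9-yl)propyl]-5-[(tert-butyldiphenylsilyloxy)methyl]tetrahydrofuran-3-yl dodecanoate | CC(C)(C)[Si](c1ccccc1)(c1ccccc1)OC[C@H]1C[C@H](OC(=O)CCCCCCCCCCC)[C@H](CCCB2C3CCCC2CCC3)O1
F12 | step 9 | (2S,3S,5R)-5-[(tert-butyldiphenylsilyloxy)methyl]-2-(pent-4-en-1-yl)tetrahydrofuran-3-yl dodecanoate | CC(C)(C)[Si](c1ccccc1)(c1ccccc1)OC[C@H]1C[C@H](OC(=O)CCCCCCCCCCC)[C@H](CCCC=C)O1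
A1 | alternative 1 | (Z)-1-[(1R)-1-(2,4,6-triisopropylphenyl)ethoxy]hept-1-ene | CCCCC/C=C\O[C@H](C)c1c(C(C)C)cc(C(C)C)cc1C(C)C
A2 | alternative 1 | dichloroketene | O=C=C(Cl)Cl
A3 | alternative 1 | (3R,4S)-2,2-dichloro-4-pentyl-3-[(1R)-1-(2,4,6-triisopropylphenyl)ethoxy]cyclobutan-1-one (cis; C13 and C14 as in the target) | O=C1C(Cl)(Cl)[C@H](O[C@H](C)c2c(C(C)C)cc(C(C)C)cc2C(C)C)[C@@H]1CCCCC
A4 | alternative 1 | (4S,5S)-5-pentyl-4-[(1R)-1-(2,4,6-triisopropylphenyl)ethoxy]dihydrofuran-2(3H)-one | O=C1C[C@H](O[C@H](C)c2c(C(C)C)cc(C(C)C)cc2C(C)C)[C@H](CCCCC)O1
A5 | alternative 2 | (2R)-2-[(1R)-1-(benzyloxy)dec-9-en-1-yl]-2,3-dihydrofuran | C=CCCCCCCC[C@@H](OCc1ccccc1)[C@H]1CC=CO1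
A6 | alternative 2 | dimethyldioxirane | CC1(C)OO1
A7 | alternative 2 | 3-[(1R)-1-(benzyloxy)dec-9-en-1-yl]-2,6-dioxabicyclo[3.1.0]hexane, oxirane oxygen trans to the C11 side chain | C=CCCCCCCC[C@@H](OCc1ccccc1)[C@H]1C[C@@H]2O[C@@H]2O1
A8 | alternative 2 | tripentylaluminium | CCCCC[Al](CCCCC)CCCCC
A9 | alternative 2 | (2S,3S,5R)-5-[(1R)-1-(benzyloxy)dec-9-en-1-yl]-2-pentyltetrahydrofuran-3-ol | C=CCCCCCCC[C@@H](OCc1ccccc1)[C@H]1C[C@H](O)[C@H](CCCCC)O1
A10 | alternative 3 | (2R)-2-(benzyloxy)undec-10-enal | C=CCCCCCCC[C@@H](OCc1ccccc1)C=O
A11 | alternative 3 | (3R)-3-(dimethylphenylsilyl)oct-1-ene | C=C[C@@H](CCCCC)[Si](C)(C)c1ccccc1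
A12 | alternative 3 | tin tetrachloride | Cl[Sn](Cl)(Cl)Cl
A13 | alternative 3 | {(2S,3R,5R)-5-[(1R)-1-(benzyloxy)dec-9-en-1-yl]-2-pentyloxolan-3-yl}dimethyl(phenyl)silane | C=CCCCCCCC[C@@H](OCc1ccccc1)[C@H]1C[C@@H]([Si](C)(C)c2ccccc2)[C@H](CCCCC)O1
A14 | alternative 3 | (2S,3R,5R)-5-[(1R)-1-(benzyloxy)dec-9-en-1-yl]-2-pentyltetrahydrofuran-3-ol | C=CCCCCCCC[C@@H](OCc1ccccc1)[C@H]1C[C@@H](O)[C@H](CCCCC)O1
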